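**Strategy.** The route rests on cutting the C1–C2 bond of the bicyclo[2.2.1]heptene (ring atoms C1, C2, C3, C4, C5, C11', C13'), whose C2 carbinol bridge, with oxygen syn to C4=C5, is the homoallylic alcohol of a carbonyl-ene reaction. In one operation the formyl carbon C2 on C3 adds across the spiro-cyclohexene to C1 of C1=C5 while H4 moves to oxygen; this closes both five-membered rings, sets C1 and C2 and places the alkene at C4=C5. The precursor is the Diels–Alder adduct of a bis-exocyclic cycloheptane diene and the (E)-formylmethylene lactone made from 1-O-acetylbritannilactone, epimerised at C3 so that the formyl group and H4 are cis.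

Key step: step 18

Remark: atom numbers are those of the target (guaianolide half C1–C15, seco-eudesmanolide half C1'–C15'). In 5–19 the ketone (later methylene) carbon is C1, the methyl-bearing carbon is C10, and the lactone carbons are C7 (carbon side) and C8 (oxygen side).
Remark: 1-O-acetylbritannilactone (20), which already carries C4', C6', C7' and C8' of the target, is taken as a purchasable catalogue natural product.
Remark: the carbinol centre C1 of 9–11 is carried as a mixture of epimers, because it is re-oxidised in step 8.

Step 1
Reactants: 1 cyclohept-4-en-1-one; 2 (R)-1-amino-2-(methoxymethyl)pyrrolidine (RAMP)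
Product: 3 RAMP hydrazone of cyclohept-4-en-1-one
Conditions: cyclohexane, reflux, water separator
Reagents that add atoms: none
Why: Hydrazone condensation of an unhindered ketone with the chiral hydrazine should go to completion once water is removed; no stereocentre is formed.

Step 2
Reactants: 3 RAMP hydrazone of cyclohept-4-en-1-one
Product: 4 RAMP hydrazone of (S)-2-methylcyclohept-4-en-1-one
Conditions: LiN(i-Pr)2, THF, 0 °C; MeI, −100 → 25 °C
Reagents that add atoms: iodomethane, CI
Why: Enders hydrazone alkylation: the lithium azaenolate, chelated by the methoxymethyl group, is methylated on one face, and the RAMP auxiliary should give the (S) centre (C10) as it does with simple cycloalkanones.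

Step 3
Reactants: 4 RAMP hydrazone of (S)-2-methylcyclohept-4-en-1-one
Product: 5 (S)-2-methylcyclohept-4-en-1-one
Conditions: saturated aqueous oxalic acid, Et2O, 25 °C
Reagents that add atoms: water, O
Why: Two-phase acid hydrolysis of the hydrazone should free the ketone without enolising C10 and return the auxiliary.

Step 4
Reactants: 5 (S)-2-methylcyclohept-4-en-1-one
Product: 7 (S)-7-methylcyclohepta-2,4-dien-1-one, via silyl enol ether 6 (not isolated)
Conditions: LiN(i-Pr)2, Me3SiCl, THF, −78 °C; then Pd(OAc)2 (1 equiv), MeCN, 25 °C
Reagents that add atoms: chlorotrimethylsilane, C[Si](C)(C)Cl (silyl group of 6 only)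
Why: Kinetic deprotonation takes the CH2 side (C5) and leaves the methine C10 untouched; Saegusa–Ito oxidation of the silyl enol ether then places C5=C6 in conjugation with C7=C8, which marks C7 as the future allylic epoxide carbon.

Step 5
Reactants: 7 (S)-7-methylcyclohepta-2,4-dien-1-one
Product: 8 (4R,5S,7S)-4,5-epoxy-7-methylcyclohept-2-en-1-one
Conditions: (R,R)-N,N'-bis(3,5-di-tert-butylsalicylidene)cyclohexane-1,2-diaminomanganese chloride (5 mol %), mCPBA, N-methylmorpholine N-oxide, CH2Cl2, −78 °C
Reagents that add atoms: 3-chloroperoxybenzoic acid, O=C(OO)c1cccc(Cl)c1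
Why: Jacobsen epoxidation of a cis-disubstituted conjugated alkene: the γ,δ-alkene C7=C8 is the electron-richer one, and the (R,R)-catalyst is expected (by analogy with indene) to deliver oxygen to the face anti to the C10 methyl group, which the substrate should also prefer; this sets C7 and C8.

Step 6
Reactants: 8 (4R,5S,7S)-4,5-epoxy-7-methylcyclohept-2-en-1-one
Product: 9 (4R,5S,7S)-4,5-epoxy-7-methylcyclohept-2-en-1-ol (C1 epimers)
Conditions: NaBH4, CeCl3·7H2O, MeOH, −78 °C
Reagents that add atoms: none
Why: Luche 1,2-reduction masks the enone as its allylic alcohol, so that the carbon nucleophile of step 7 meets only the vinyl epoxide; the configuration formed at C1 is immaterial.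

Step 7
Reactants: 9 (4R,5S,7S)-4,5-epoxy-7-methylcyclohept-2-en-1-ol
Product: 11 trans-fused hydroxy lactone, via hydroxy acid 10 (not isolated)
Conditions: LiCH2CO2Li (AcOH, 2 LiN(i-Pr)2), 1,2-dimethoxyethane, 0 → 45 °C; then 1 M HCl to pH 3, 25 °C
Reagents that add atoms: acetic acid, CC(=O)O
Why: Epoxide opening by the acetate dianion should occur at the allylic carbon C7 with inversion (SN2), which puts the new C7–C11 bond trans to the C8 oxygen; the γ-hydroxy acid lactonises on acidification to the trans-fused γ-lactone.

Step 8
Reactants: 11 trans-fused hydroxy lactone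
Product: 12 enone lactone
Conditions: MnO2, CH2Cl2, 25 °C
Reagents that add atoms: none
Why: Selective oxidation of the allylic alcohol with activated MnO2 restores the C1 ketone in conjugation with C5=C6 and leaves the lactone alone.

Step 9
Reactants: 12 enone lactone
Product: 13 aldol (mixture at C5 and at the carbinol carbon)
Conditions: LiBH(s-Bu)3, THF, −78 °C; then CH3CHO, −78 °C
Reagents that add atoms: acetaldehyde, CC=O
Why: Reductive aldol reaction: conjugate hydride addition generates the C1/C5 enolate regiospecifically, away from C10, and this adds to acetaldehyde; the two new centres are removed in step 10.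

Step 10
Reactants: 13 aldol
Product: 15 (E)-ethylidene ketone, via mesylate 14 (not isolated)
Conditions: MsCl, Et3N, CH2Cl2, 0 → 25 °C
Reagents that add atoms: methanesulfonyl chloride, CS(=O)(=O)Cl (mesyl group of 14 only)
Why: Mesylation and E1cB elimination of the β-mesyloxy ketone should give the exocyclic enone as the more stable (E)-isomer (methyl anti to the carbonyl carbon) under conditions too mild to epimerise C10.

Step 11
Reactants: 15 (E)-ethylidene ketone
Product: 16 diene with saturated lactone
Conditions: Zn, CH2Br2, TiCl4, THF, 0 °C; then 15, CH2Cl2, 25 °C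
Reagents that add atoms: dibromomethane, BrCBr
Why: Takai–Lombardo methylenation turns the enone carbonyl into the exocyclic methylene with a non-basic reagent, so the lactone is untouched and the α-centre C10 keeps its configuration.

Step 12
Reactants: 16 diene with saturated lactone
Product: 19 guaianolide diene, via Mannich base 17 (not isolated), via methiodide 18 (not isolated)
Conditions: LiN(i-Pr)2, THF, −78 °C; CH2=NMe2+ I−, −78 → 25 °C; then MeI, MeOH, 25 °C; then aqueous NaHCO3, CH2Cl2, 25 °C
Reagents that add atoms: dimethyl(methylidene)ammonium iodide, C=[N+](C)C.[I-]; iodomethane, CI (N-methyl group of 18 only)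
Why: α-Methylenation of the lactone by Mannich reaction of its enolate with Eschenmoser's salt, quaternisation and E1cB loss of trimethylamine; the ring-fusion centre C7 is not enolisable, so no stereocentre is affected.

Step 13
Reactants: 20 1-O-acetylbritannilactone
Product: 21 6'-O-TBS-1'-O-acetylbritannilactone
Conditions: TBSOTf, 2,6-lutidine, CH2Cl2, −78 → 0 °C
Reagents that add atoms: tert-butyldimethylsilyl trifluoromethanesulfonate, CC(C)(C)[Si](C)(C)OS(=O)(=O)C(F)(F)F
Why: Silyl ether formation at the hindered allylic alcohol with the silyl triflate keeps 6'-OH from forming a lactol with the later aldehyde and from being acetylated in step 19.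

Step 14
Reactants: 21 6'-O-TBS-1'-O-acetylbritannilactone
Product: 22 (E)-alkylidene lactone diethyl acetal
Conditions: 3,3-diethoxyprop-1-ene (10 equiv), second-generation Hoveyda–Grubbs catalyst (10 mol %), 2,6-dichloro-1,4-benzoquinone (20 mol %), toluene, 80 °C
Reagents that add atoms: 3,3-diethoxyprop-1-ene, C=CC(OCC)OCC
Why: Olefin cross-metathesis of the α-methylene lactone with an excess of the acrolein acetal exchanges the exocyclic CH2 for CH–CH(OEt)2 and should give the more stable (E)-alkylidene lactone (new substituent anti to the lactone carbonyl); the tetrasubstituted C5'=C10' alkene cannot take part.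

Step 15
Reactants: 22 (E)-alkylidene lactone diethyl acetal
Product: 23 (E)-formylmethylene lactone
Conditions: pyridinium p-toluenesulfonate, acetone–H2O, 40 °C
Reagents that add atoms: water, O
Why: Mild acid hydrolysis of the allylic acetal frees the enal without loss of the silyl ether or the acetate; the (E)-geometry, also the thermodynamic one, is kept.

Step 16
Reactants: 19 guaianolide diene; 23 (E)-formylmethylene lactone
Product: 24 Diels–Alder adduct (C3 epimer of 25)
Conditions: 19 (1.3 equiv), toluene, BHT, 70 °C
Reagents that add atoms: none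
Why: Diels–Alder reaction of the s-cis-locked diene with the doubly activated dienophile: the formyl group directs C3 to the methyl-bearing terminus C4 and the quaternary C11' to the CH2 terminus C13', the diene is attacked anti to the C10 methyl group and the dienophile on the convex face of its cis-fused lactone (anti to C6'), and the transition state with the lactone carbonyl exo and the formyl group endo, which the (E)-geometry allows and both groups prefer, sets C11' and C4 as in the target and leaves the formyl group at C3 cis to the C4 methyl group.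

Step 17
Reactants: 24 Diels–Alder adduct
Product: 25 formyl spiro-cyclohexene (ene precursor)
Conditions: DBU (0.1 equiv), CH2Cl2, 25 °C; chromatography, recovered 24 re-equilibrated
Reagents that add atoms: none
Why: Base-mediated epimerisation through the aldehyde enolate at C3, the only enolisable centre of the new ring, should favour or at least populate 25, whose formyl group is equatorial, trans to the C4 methyl group and to C7' and therefore cis to H4; C4 and C11' cannot change.

Step 18
Reactants: 25 formyl spiro-cyclohexene
Product: 26 7-norbornenol (2-deacetyl 6'-O-TBS target)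
Conditions: MeAlCl2 (2.2 equiv), CH2Cl2, −78 → 0 °C
Reagents that add atoms: none
Why: Proposed new method: MeAlCl2 binds the formyl oxygen, C2 adds to C1 of the tetrasubstituted C1=C5 alkene from the face that carries the formyl group while the syn hydrogen H4 passes to oxygen through a six-membered array, so that the alkene moves to C4=C5 and the aluminium alkoxide is fixed by loss of methane; the closest known reaction type is the Lewis-acid-promoted intramolecular carbonyl-ene (Prins) cyclisation of unsaturated aldehydes to bridged homoallylic alcohols. The C1–C2 bond closes both five-membered rings of the bicyclo[2.2.1]heptene at once, transannularly across the 1,4-positions of the cyclohexene boat (5-exo-trig counted through C11'–C13', 5-endo-trig through C4–C5). C1 is set by the tether, because C2 on C3 can reach only one face of C1, and C2 is set by the cyclic hydrogen transfer, which holds oxygen over C4 and hence syn to the new C4=C5 alkene. The step needs transfer of H4 and not of H6, and attack on C1=C5 and not on the C5'=C10' alkene of the seco-eudesmane ring. The first is secured by H4 being cis to the formyl group and nearest to oxygen; the second by the trans arrangement of the formyl group and C7' on the cyclohexene (a chair-like six-membered closure onto C5' needs them cis, as in 24), by the silyl ether and side chain that flank C5', and by using epimerically pure 25 at low temperature.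

Step 19
Reactants: 26 7-norbornenol
Product: 27 2-O-acetyl 6'-O-TBS compound
Conditions: Ac2O, DMAP, Et3N, CH2Cl2, 25 °C
Reagents that add atoms: acetic anhydride, CC(=O)OC(C)=O
Why: DMAP-catalysed acetylation of the only free hydroxyl group (C2–OH) installs the second acetate; no stereocentre is touched.

Step 20
Reactants: 27 2-O-acetyl 6'-O-TBS compound
Product: 28 CNP0211028.3 (target)
Conditions: HF·pyridine, pyridine, THF, 0 → 25 °C
Reagents that add atoms: none
Why: Fluoride cleavage of the silyl ether under buffered acidic conditions frees 6'-OH without acyl migration, acetate loss or addition to the α-methylene lactone.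

**Compound list**

1 | cyclohept-4-en-1-one | O=C1CCC=CCC1 | starting material
2 | (R)-1-amino-2-(methoxymethyl)pyrrolidine (RAMP) | COC[C@H]1CCCN1N | starting material
3 | RAMP hydrazone of cyclohept-4-en-1-one | COC[C@H]1CCCN1N=C1CCC=CCC1 | intermediate
4 | RAMP hydrazone of (S)-2-methylcyclohept-4-en-1-one (amino group anti to the methyl-bearing carbon) | COC[C@H]1CCCN1/N=C1\CCC=CC[C@@H]1C | intermediate
5 | (S)-2-methylcyclohept-4-en-1-one | C[C@H]1CC=CCCC1=O | intermediate
6 | (S)-trimethyl[(7-methylcyclohepta-1,4-dien-1-yl)oxy]silane | C[C@H]1CC=CCC=C1O[Si](C)(C)C | intermediate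
7 | (S)-7-methylcyclohepta-2,4-dien-1-one | C[C@H]1CC=CC=CC1=O | intermediate
8 | (4R,5S,7S)-4,5-epoxy-7-methylcyclohept-2-en-1-one (epoxide trans to methyl) | C[C@H]1C[C@@H]2O[C@@H]2C=CC1=O | intermediate
9 | (4R,5S,7S)-4,5-epoxy-7-methylcyclohept-2-en-1-ol, both C1 epimers | C[C@H]1C[C@@H]2O[C@@H]2C=CC1O | intermediate
10 | hydroxy acid: (7S,8S,10S), C7–CH2CO2H trans to C8–OH, C5=C6 alkene, C1 carbinol epimers | OC(=O)C[C@H]1C=CC(O)[C@@H](C)C[C@@H]1O | intermediate
11 | hydroxy lactone: (7S,8S,10S) trans-fused γ-lactone (C11H2 on C7, O on C8), C5=C6 alkene, C1 carbinol epimers | C1C(=O)O[C@H]2C[C@H](C)C(O)C=C[C@H]12 | intermediate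
12 | enone lactone: as 11 with C1 ketone | C1C(=O)O[C@H]2C[C@H](C)C(=O)C=C[C@H]12 | intermediate
13 | aldol: C1 ketone, 1-hydroxyethyl on C5, mixture at C5 and carbinol carbon | C1C(=O)O[C@H]2C[C@H](C)C(=O)C(C(C)O)C[C@H]12 | intermediate
14 | mesylate of 13 | C1C(=O)O[C@H]2C[C@H](C)C(=O)C(C(C)OS(C)(=O)=O)C[C@H]12 | intermediate
15 | (E)-ethylidene ketone: C1 ketone, C5=CH–CH3 with methyl anti to C1 | C1C(=O)O[C@H]2C[C@H](C)C(=O)/C(=C/C)C[C@H]12 | intermediate
16 | diene with saturated lactone: 1-methylene, (E)-5-ethylidene | C1C(=O)O[C@H]2C[C@H](C)C(=C)/C(=C/C)C[C@H]12 | intermediate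
17 | Mannich base: 11-(dimethylaminomethyl) lactone, C11 epimers | CN(C)CC1C(=O)O[C@H]2C[C@H](C)C(=C)/C(=C/C)C[C@H]12 | intermediate
18 | methiodide of 17 | C[N+](C)(C)CC1C(=O)O[C@H]2C[C@H](C)C(=C)/C(=C/C)C[C@H]12.[I-] | intermediate
19 | guaianolide diene: (7R,8S,10S) trans-fused α-methylene-γ-lactone, 1-methylene, (E)-5-ethylidene, 10-methyl | C=C1C(=O)O[C@H]2C[C@H](C)C(=C)/C(=C/C)C[C@H]12 | intermediate
20 | 1-O-acetylbritannilactone | C=C1C(=O)O[C@@H]2CC(C)=C([C@@H](C)CCCOC(C)=O)[C@@H](O)[C@H]12 | starting material
21 | 6'-O-TBS-1'-O-acetylbritannilactone | C=C1C(=O)O[C@@H]2CC(C)=C([C@@H](C)CCCOC(C)=O)[C@@H](O[Si](C)(C)C(C)(C)C)[C@H]12 | intermediate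
22 | (E)-alkylidene lactone diethyl acetal (C11'=C3H–CH(OEt)2, acetal carbon anti to C12') | CCOC(OCC)/C=C1/C(=O)O[C@@H]2CC(C)=C([C@@H](C)CCCOC(C)=O)[C@@H](O[Si](C)(C)C(C)(C)C)[C@H]12 | intermediate
23 | (E)-formylmethylene lactone (C11'=C3H–C2HO, formyl anti to C12') | O=C/C=C1/C(=O)O[C@@H]2CC(C)=C([C@@H](C)CCCOC(C)=O)[C@@H](O[Si](C)(C)C(C)(C)C)[C@H]12 | intermediate
24 | Diels–Alder adduct, formyl group at C3 cis to the C4 methyl group (C3 epimer of 25) | C=C1C(=O)O[C@H]2C[C@H](C)C3=C(C[C@H]12)[C@H](C)[C@H](C=O)[C@]4(C3)C(=O)O[C@@H]5CC(C)=C([C@@H](C)CCCOC(C)=O)[C@@H](O[Si](C)(C)C(C)(C)C)[C@@H]54 | intermediate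
25 | formyl spiro-cyclohexene, 6'-O-TBS, formyl group cis to H4 and to C12' | C=C1C(=O)O[C@H]2C[C@H](C)C3=C(C[C@H]12)[C@H](C)[C@@H](C=O)[C@]4(C3)C(=O)O[C@@H]5CC(C)=C([C@@H](C)CCCOC(C)=O)[C@@H](O[Si](C)(C)C(C)(C)C)[C@@H]54 | intermediate
26 | 7-norbornenol, 2-deacetyl 6'-O-TBS target, C2–OH syn to C4=C5 | C=C1C(=O)O[C@H]2C[C@H](C)[C@@]34C[C@]5(C(=O)O[C@@H]6CC(C)=C([C@@H](C)CCCOC(C)=O)[C@@H](O[Si](C)(C)C(C)(C)C)[C@@H]65)[C@@H](C(C)=C3C[C@H]12)[C@H]4O | intermediate
27 | 2-O-acetyl 6'-O-TBS compound | C=C1C(=O)O[C@H]2C[C@H](C)[C@@]34C[C@]5(C(=O)O[C@@H]6CC(C)=C([C@@H](C)CCCOC(C)=O)[C@@H](O[Si](C)(C)C(C)(C)C)[C@@H]65)[C@@H](C(C)=C3C[C@H]12)[C@H]4OC(C)=O | intermediate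
28 | CNP0211028.3 | C=C1C(=O)O[C@H]2C[C@H](C)[C@@]34C[C@]5(C(=O)O[C@@H]6CC(C)=C([C@@H](C)CCCOC(C)=O)[C@@H](O)[C@@H]65)[C@@H](C(C)=C3C[C@H]12)[C@H]4OC(C)=O | target

**Totals.** Total step count: 20. Longest linear sequence: 17 steps (steps 1–12 and 16–20).

**Steps most likely to fail**

Step 18. The boat in which C2 touches C1 may be too strained to reach, the endo methyl group on C4 being pressed against C7'. The activated aldehyde may then add to the C5'=C10' alkene through an unstrained six-membered closure, or the allylic silyl ether may ionise. The fallback uses known reaction types and sets out from 25. Irradiation (about 300 nm, MeCN, 0 °C) should give, by intramolecular Paternò–Büchi cycloaddition, the oxetane F1, with its C2–C1 and O–C5 bonds both forced onto the formyl-bearing face. Acid-catalysed oxetane opening (BF3·OEt2, CH2Cl2, −40 °C) should then cleave the tertiary C5–O bond with loss of the neighbouring syn hydrogen H4 and return to the route at 26.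

Step 16. The two transition states that differ in which carbonyl group is endo may be poorly discriminated, so that C11' forms with the wrong configuration relative to C4; or the cycloaddition may be slow enough for the diene to dimerise. The fallback sets out from 22 and 19. The acetal 22 is ionised with Me3SiOTf (catalytic, 2,6-di-tert-butylpyridine, CH2Cl2, −78 °C) to an alkoxyallyl cation, a far more reactive dienophile. This cationic Diels–Alder reaction of an α,β-unsaturated acetal should proceed at low temperature with the same sense of addition and give the acetal adduct F2. Hydrolysis (pyridinium p-toluenesulfonate, acetone–H2O) returns to the route at 24. Because the aldehyde stays masked, no closure onto C5'=C10' can intervene.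

Step 14. The hindered 1,1-disubstituted alkene next to C7' may fail to enter the metathesis cycle, or ruthenium hydrides may move the exocyclic double bond into the lactone ring. The fallback sets out from 21. Oxidative cleavage with OsO4 (catalytic) and NaIO4 (2,6-lutidine, dioxane–H2O) should remove the exocyclic methylene, the tetrasubstituted alkene being too hindered for osmylation, and give the α-keto lactone F3 (in equilibrium with its enol). Wittig reaction with Ph3P=CHCHO (toluene, 80 °C) then returns to the route at 23; any (Z)-isomer is equilibrated with a trace of iodine in light.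

Further compounds
F1 | step 18 | oxetane (C2–C1 and O–C5 bonds, C4 still bearing H and methyl) | C=C1C(=O)O[C@H]2C[C@H](C)[C@@]34C[C@]5(C(=O)O[C@@H]6CC(C)=C([C@@H](C)CCCOC(C)=O)[C@@H](O[Si](C)(C)C(C)(C)C)[C@@H]65)[C@@H]([C@@H](C)[C@@]37C[C@H]12)[C@H]4O7
F2 | step 16 | diethyl acetal of Diels–Alder adduct 24 | C=C1C(=O)O[C@H]2C[C@H](C)C3=C(C[C@H]12)[C@H](C)[C@H](C(OCC)OCC)[C@]4(C3)C(=O)O[C@@H]5CC(C)=C([C@@H](C)CCCOC(C)=O)[C@@H](O[Si](C)(C)C(C)(C)C)[C@@H]54
F3 | step 14 | 6'-O-TBS 13'-nor-11'-oxo lactone (α-keto lactone) | O=C1C(=O)O[C@@H]2CC(C)=C([C@@H](C)CCCOC(C)=O)[C@@H](O[Si](C)(C)C(C)(C)C)[C@H]12
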